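**Retrosynthetic overview**
1. Target 8 comes from acetal hydrolysis of pyrrole acetal 7, which comes from Paal–Knorr condensation of ammonia with the 1,4-diketone 6 (1,1-dimethoxyhexacosane-2,5-dione).
2. Key disconnection of 6 at C4–C5: docosanoyl chloride 3 (acyl electrophile) plus the ketone homoenolate ⁻CH2CH2C(=O)CH(OMe)2, used as zinc homoenolate 5.
3. Homoenolate 5 comes from strain-driven ring opening of cyclopropanol 2, made by Kulinkovich cyclopropanation of methyl dimethoxyacetate 1.
4. Ring order: a sacrificial cyclopropane (step 1, opened in step 2), then the pyrrole, the only ring of the target, in the last step.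

Assumption: the target has no stereocentre and no double-bond geometry, so "single enantiomer" means the achiral compound itself; docosanoyl (behenoyl) chloride is taken as a purchasable reagent.

**Step 1**
Reactants: 1 methyl 2,2-dimethoxyacetate
Product: 2 1-(dimethoxymethyl)cyclopropan-1-ol
Conditions: EtMgBr (2.6 equiv, slow addition), Ti(OiPr)4 (20 mol %), THF, 0 °C→rt; sat. aq NH4Cl (no mineral acid)
Reagents that add atoms: ethylmagnesium bromide, CC[Mg]Br
Why: Kulinkovich cyclopropanation, in which the titanacyclopropane formed from EtMgBr and Ti(OiPr)4 adds twice to the ester carbonyl as a 1,2-dicarbanion while the acetal is inert to Grignard and titanium reagents; no stereocentre is formed.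

**Step 2**
Reactants: 2 1-(dimethoxymethyl)cyclopropan-1-ol; 3 docosanoyl chloride
Product: 6 1,1-dimethoxyhexacosane-2,5-dione, via ethylzinc 1-(dimethoxymethyl)cyclopropan-1-olate 4 (not isolated), via ethyl(4,4-dimethoxy-3-oxobutyl)zinc 5 (not isolated)
Conditions: Et2Zn (1.0 equiv), THF, 0 °C→rt; then 3, Pd(PPh3)4 (5 mol %), THF–DMA, rt→40 °C; aq NH4Cl
Reagents that add atoms: none
Why: The zinc cyclopropanolate opens by strain release to the zinc ketone homoenolate, whose nucleophilic β-carbon is acylated by the acyl-palladium species from 3 (Pd-catalysed Negishi-type acylation of a cyclopropanol-derived homoenolate), giving the 1,4-diketone directly; the cyclopropane is symmetric, so there is no regiochemical or stereochemical issue.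

**Step 3**
Reactants: 6 1,1-dimethoxyhexacosane-2,5-dione
Product: 8 5-henicosyl-1H-pyrrole-2-carbaldehyde, via 2-(dimethoxymethyl)-5-henicosyl-1H-pyrrole 7 (not isolated)
Conditions: NH4OAc (8 equiv), MeOH–THF (1:1), 55 °C; then AcOH–H2O (4:1) added to the same flask, rt
Reagents that add atoms: ammonium acetate, CC(=O)[O-].[NH4+]; water, O
Why: Paal–Knorr pyrrole synthesis in methanol keeps the acetal intact while ammonia bridges the two ketones, and the resulting 2-(dimethoxymethyl)pyrrole then hydrolyses very readily in dilute aqueous acid (azafulvenium-assisted) to the aldehyde; no stereocentre is involved.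

**Compound list**
1 | methyl 2,2-dimethoxyacetate | COC(OC)C(=O)OC | starting material
2 | 1-(dimethoxymethyl)cyclopropan-1-ol | COC(OC)C1(O)CC1 | intermediate
3 | docosanoyl chloride | CCCCCCCCCCCCCCCCCCCCCC(=O)Cl | starting material
4 | ethylzinc 1-(dimethoxymethyl)cyclopropan-1-olate | CC[Zn]OC1(CC1)C(OC)OC | intermediate
5 | ethyl(4,4-dimethoxy-3-oxobutyl)zinc | CC[Zn]CCC(=O)C(OC)OC | intermediate
6 | 1,1-dimethoxyhexacosane-2,5-dione | COC(OC)C(=O)CCC(=O)CCCCCCCCCCCCCCCCCCCCC | intermediate
7 | 2-(dimethoxymethyl)-5-henicosyl-1H-pyrrole | CCCCCCCCCCCCCCCCCCCCCc1ccc(C(OC)OC)[nH]1 | intermediate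
8 | 5-henicosyl-1H-pyrrole-2-carbaldehyde | CCCCCCCCCCCCCCCCCCCCCc1ccc(C=O)[nH]1 | target

**Total step count:** 3
**Longest linear sequence:** 3 steps (1 → 2 → 6 → 8; 3 enters at step 2)

**Steps most likely to fail, with fallbacks**

Step 2 (highest risk). O-acylation of the zinc cyclopropanolate, or β-hydride elimination of the palladium homoenolate to the enone, may outrun C-acylation. The fallback replaces the homoenolate by an acyl anion and sets out from 2 and 3. Cyclopropanol 2 is opened oxidatively (Pd(OAc)2 cat., pyridine, O2, toluene, 80 °C) to 1,1-dimethoxybut-3-en-2-one F3. Acid chloride 3 is reduced (H2, Pd/BaSO4, 2,6-lutidine, THF, Rosenmund) to docosanal F4. A thiazolium-catalysed Stetter reaction (3-benzyl-5-(2-hydroxyethyl)-4-methylthiazolium chloride 10 mol %, Et3N, dioxane, 70 °C) adds the Breslow intermediate of F4 to F3 and comes back to the route at 6.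

Step 1. The chelating α,α-dialkoxy ester may react sluggishly in the Kulinkovich reaction, and 2 is small, volatile and water-soluble. The fallback leaves the cyclopropanol out and builds the same C3–C4 bond region with an α-halo ketone as enolonium equivalent; it sets out from 3. Acylation of potassium ethyl malonate (MgCl2, Et3N, MeCN, then decarboxylation on work-up) gives ethyl 3-oxotetracosanoate F1. Its enolate (K2CO3, acetone, rt) is alkylated by purchased 3-bromo-1,1-dimethoxypropan-2-one to racemic ethyl 2-(3,3-dimethoxy-2-oxopropyl)-3-oxotetracosanoate F2. Neutral dealkoxycarbonylation (NaCl, H2O, DMSO, 140 °C) then gives 6, where the fallback rejoins the route.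

Step 3. Premature loss of the acetal in the presence of ammonia would expose a 1,2,5-tricarbonyl that can close to a 3-hydroxypyridine, and the NH-pyrrole acetal can oligomerise through its azafulvenium ion. The fallback carries a removable N-substituent through ring formation and sets out from 6. Paal–Knorr condensation with 3-aminopropanenitrile (AcOH cat., MeOH–THF, 50 °C) gives 3-[2-(dimethoxymethyl)-5-henicosyl-1H-pyrrol-1-yl]propanenitrile F5. Aqueous AcOH hydrolyses it to 3-(2-formyl-5-henicosyl-1H-pyrrol-1-yl)propanenitrile F6. Retro-aza-Michael cleavage (t-BuOK, THF, 0 °C→rt) expels the cyanoethyl group and comes back to the route at 8.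

**Further compounds**
F1 | step 1 | ethyl 3-oxotetracosanoate | CCCCCCCCCCCCCCCCCCCCCC(=O)CC(=O)OCC
F2 | step 1 | ethyl 2-(3,3-dimethoxy-2-oxopropyl)-3-oxotetracosanoate (racemic) | CCOC(=O)C(CC(=O)C(OC)OC)C(=O)CCCCCCCCCCCCCCCCCCCCC
F3 | step 2 | 1,1-dimethoxybut-3-en-2-one | C=CC(=O)C(OC)OC
F4 | step 2 | docosanal | CCCCCCCCCCCCCCCCCCCCCC=O
F5 | step 3 | 3-[2-(dimethoxymethyl)-5-henicosyl-1H-pyrrol-1-yl]propanenitrile | CCCCCCCCCCCCCCCCCCCCCc1ccc(C(OC)OC)n1CCC#N
F6 | step 3 | 3-(2-formyl-5-henicosyl-1H-pyrrol-1-yl)propanenitrile | CCCCCCCCCCCCCCCCCCCCCc1ccc(C=O)n1CCC#N
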